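Everything rests on disconnecting ring B at C8–C9. The feature exploited is that the adjacent stereocentres C8 (H, CH3) and C9 (quaternary: CH3, C11) sit in a ring B whose C6–C7 edge is unsubstituted, so a [3,3] shift can forge C8–C9, leave a disposable C6=C7 alkene and deliver C11 as a carboxyl group. The silyl ketene acetal of a ring A-fused δ-lactone, in which C11 acylates the C6 oxygen and C6 carries a (Z)-propenyl group, contracts through an enforced boat; one operation closes ring B and sets C8 and C9 from the C6 carbinol. Ring A comes from an asymmetric Diels–Alder reaction, the side chain from an acetylide addition.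

Key step: step 16

Remarks
- Numbering used throughout: ring A = C1, C2, C3, C4 (CH3, CO2Me), C5 (ring-fusion CH), C10 (ring-fusion alkene carbon); ring B = C5, C6, C7, C8 (CH3), C9 (CH3, side chain), C10; side chain C11–C15 outward from C9 (C13 carbinol, C14 and C15 acetoxylated).
- Assumption: the facial sense of the copper catalyst (step 5) and of the oxazaborolidine (step 8) is assigned from the usual chelate and large/small-group models; the enantiomeric ligand would be used if the sense proved opposite.
- C10 in 8–13 and C9 in 19–22 are deliberately left uncontrolled: C10 is oxidised in step 11 and C9 is planarised in step 16, so the epimers converge. The SMILES show the expected C10 epimer and one C9 epimer.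
- The C6 descriptor changes from S (alkynyl compounds 11–21) to R (alkenyl lactone 22) by CIP priority only. The geometry of 22 (propenyl cis to H5 on the lactone ring, Z alkene) was checked against a suprafacial shift and leads to the (8R,9S) acid 25; no structure needed correction.

Step 1
Reactants: 1 mesaconic acid
Product: 2 dimethyl mesaconate
Conditions: MeOH, H2SO4 (cat.), reflux
Reagents that add atoms: methanol, CO
Why: Fischer esterification of both carboxyl groups under acid catalysis leaves the E alkene untouched.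

Step 2
Reactants: 2 dimethyl mesaconate
Product: 3 (E)-4-methoxy-3-methyl-4-oxobut-2-enoic acid (mesaconic acid 1-methyl ester)
Conditions: KOH (1.0 equiv), MeOH/H2O, 0 °C → rt; then HCl
Reagents that add atoms: potassium hydroxide, [K+].[OH-]
Why: Regioselective saponification with one equivalent of hydroxide should cleave the less hindered ester on the CH carbon faster than the ester on the methyl-bearing alkene carbon, which places the free acid where the imide is needed.

Step 3
Reactants: 3 (E)-4-methoxy-3-methyl-4-oxobut-2-enoic acid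
Product: 5 methyl (E)-2-methyl-4-oxo-4-(2-oxo-1,3-oxazolidin-3-yl)but-2-enoate, via mixed pivalic anhydride 4 (not isolated)
Conditions: t-BuCOCl, Et3N, THF, −20 °C; then oxazolidin-2-one, LiCl, rt
Reagents that add atoms: oxazolidin-2-one, O=C1NCCO1
Why: N-Acylation of the oxazolidinone through the mixed anhydride, which is attacked at its less hindered unsaturated acyl carbon, installs the two-point-binding imide without touching the alkene geometry.

Step 4
Reactants: 6 (E)-crotonaldehyde
Product: 7 (E)-1-(triethylsilyloxy)buta-1,3-diene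
Conditions: Et3SiOTf, Et3N, Et2O, 0 °C → rt
Reagents that add atoms: triethylsilyl trifluoromethanesulfonate, CC[Si](CC)(CC)OS(=O)(=O)C(F)(F)F
Why: Silyl dienol ether formation by O-silylation and gamma-deprotonation of the enal gives the 1-silyloxydiene, whose triethylsilyl ether should survive the next five steps yet be cleavable beside a tert-butyldimethylsilyl ether.

Step 5
Reactants: 5 methyl (E)-2-methyl-4-oxo-4-(2-oxo-1,3-oxazolidin-3-yl)but-2-enoate; 7 (E)-1-(triethylsilyloxy)buta-1,3-diene
Product: 8 methyl (1R,5R,6S)-1-methyl-6-[(2-oxo-1,3-oxazolidin-3-yl)carbonyl]-5-(triethylsilyloxy)cyclohex-3-ene-1-carboxylate (4R,5S,10R; ester trans to the imide carbonyl, silyloxy group cis to it)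
Conditions: [Cu((S,S)-t-Bu-box)](SbF6)2 (10 mol %), CH2Cl2, −40 → 0 °C
Reagents that add atoms: none
Why: In this Lewis-acid-catalysed Diels–Alder reaction the imide chelates divalent copper in a square-planar s-cis complex whose tert-butyl group shields the Si face of the imide alpha carbon, so the diene should add to the Re face and set C5, while the E geometry fixes C4 relative to C5, the oxygenated diene terminus bonds alpha to the chelated carbonyl (C10–C5), and the endo mode places the silyloxy group cis to the acyl group.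

Step 6
Reactants: 8 cycloadduct imide
Product: 9 methyl (1R,5R,6S)-6-[methoxy(methyl)carbamoyl]-1-methyl-5-(triethylsilyloxy)cyclohex-3-ene-1-carboxylate (4R,5S,10R)
Conditions: MeNH(OMe)·HCl, AlMe3, CH2Cl2, 0 °C → rt
Reagents that add atoms: N,O-dimethylhydroxylamine hydrochloride, CNOC.Cl
Why: Weinreb amide formation by aminolysis of the exocyclic imide carbonyl with the aluminium amide removes the oxazolidinone, while the neopentyl C4 methyl ester is far less reactive and no stereocentre is touched.

Step 7
Reactants: 9 Weinreb amide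
Product: 10 methyl (1R,5R,6S)-6-(but-2-ynoyl)-1-methyl-5-(triethylsilyloxy)cyclohex-3-ene-1-carboxylate (4R,5S,10R)
Conditions: MeC≡CMgBr, THF, 0 °C
Reagents that add atoms: 1-propynylmagnesium bromide, CC#C[Mg]Br
Why: In this Weinreb ketone synthesis the alkynyl Grignard reagent adds once to give a chelated tetrahedral intermediate that releases the C6 ynone only on work-up, and the silyl ether keeps the C10 oxygen from adding to the ynone.

Step 8
Reactants: 10 ynone
Product: 11 methyl (1R,5R,6R)-6-[(1S)-1-hydroxybut-2-yn-1-yl]-1-methyl-5-(triethylsilyloxy)cyclohex-3-ene-1-carboxylate (4R,5R,6S,10R)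
Conditions: (S)-Me-CBS oxazaborolidine (20 mol %), catecholborane, CH2Cl2, −78 °C
Reagents that add atoms: none
Why: In this Corey–Bakshi–Shibata reduction the slim alkynyl group acts as the small and the branched ring carbon C5 as the large substituent, so the (S)-oxazaborolidine should deliver hydride under reagent control to give the (6S) propargylic alcohol, and catecholborane at low temperature leaves the ring alkene alone.

Step 9
Reactants: 11 propargylic alcohol
Product: 12 methyl (1R,5R,6S)-6-[(1S)-1-(tert-butyldimethylsilyloxy)but-2-yn-1-yl]-1-methyl-5-(triethylsilyloxy)cyclohex-3-ene-1-carboxylate (4R,5S,6S,10R)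
Conditions: t-BuMe2SiOTf, 2,6-lutidine, CH2Cl2, −78 → 0 °C
Reagents that add atoms: tert-butyldimethylsilyl trifluoromethanesulfonate, CC(C)(C)[Si](C)(C)OS(=O)(=O)C(F)(F)F
Why: Silyl ether formation with the reactive silyl triflate masks the hindered C6 hydroxyl with a group that outlasts the triethylsilyl ether.

Step 10
Reactants: 12 bis-silyl ether
Product: 13 methyl (1R,5R,6S)-6-[(1S)-1-(tert-butyldimethylsilyloxy)but-2-yn-1-yl]-5-hydroxy-1-methylcyclohex-3-ene-1-carboxylate (4R,5S,6S,10R)
Conditions: PPTS, MeOH/CH2Cl2, 0 °C → rt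
Reagents that add atoms: none
Why: Selective desilylation by mild acid-catalysed methanolysis removes the triethylsilyl ether much faster than the tert-butyldimethylsilyl ether and frees only the allylic C10 alcohol.

Step 11
Reactants: 13 allylic alcohol
Product: 14 methyl (1R,2R)-2-[(1S)-1-(tert-butyldimethylsilyloxy)but-2-yn-1-yl]-1-methyl-3-oxocyclohex-4-ene-1-carboxylate (4R,5R,6S)
Conditions: Dess–Martin periodinane, CH2Cl2, rt
Reagents that add atoms: none
Why: Dess–Martin oxidation of the allylic alcohol gives the enone under neutral conditions that avoid beta-elimination of the C6 silyloxy group and epimerisation at C5, and it merges both C10 epimers.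

Step 12
Reactants: 14 enone
Product: 16 methyl (1R,2R)-2-[(1S)-1-(tert-butyldimethylsilyloxy)but-2-yn-1-yl]-1-methyl-3-(trifluoromethylsulfonyloxy)cyclohex-3-ene-1-carboxylate (4R,5R,6S), via lithium enolate 15 (not isolated)
Conditions: LiBH(s-Bu)3, THF, −78 °C; then PhNTf2, −78 → 0 °C
Reagents that add atoms: N-phenylbis(trifluoromethanesulfonimide), O=S(=O)(N(c1ccccc1)S(=O)(=O)C(F)(F)F)C(F)(F)F
Why: Reductive enol triflate formation, in which conjugate hydride addition to the beta-unsubstituted cyclohexenone gives the C1(10) enolate regiospecifically and O-sulfonylation traps it, fixes the double bond at C1=C10 without any deprotonation at C5.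

Step 13
Reactants: 16 enol triflate; 17 methyl 2-bromopropanoate
Product: 19 methyl (1R,2R)-2-[(1S)-1-(tert-butyldimethylsilyloxy)but-2-yn-1-yl]-3-(1-methoxy-1-oxopropan-2-yl)-1-methylcyclohex-3-ene-1-carboxylate (4R,5R,6S; C9 epimers), via Reformatsky reagent 18 (not isolated)
Conditions: 17, Zn dust (Me3SiCl-activated), THF, rt; then 16, Pd(dba)2 (5 mol %), P(t-Bu)3 (10 mol %), THF, rt → 50 °C
Reagents that add atoms: none
Why: Zinc insertion into the alpha-bromo ester gives the Reformatsky reagent, which undergoes a Negishi-type cross-coupling with the enol triflate under zerovalent palladium catalysis to form C9–C10 with the alkene held at C1=C10, and the C9 epimer mixture is of no consequence because C9 is planarised in step 16.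

Step 14
Reactants: 19 silyl ether diester
Product: 21 methyl (1S,4S,8R,8aR)-4,8-dimethyl-3-oxo-1-(prop-1-yn-1-yl)-3,4,6,7,8,8a-hexahydro-1H-isochromene-8-carboxylate (4R,5R,6S; 9S drawn), via hydroxy ester 20 (not isolated)
Conditions: HF·pyridine, THF, 0 °C → rt; then PPTS (cat.), PhMe, 60 °C
Reagents that add atoms: none
Why: Fluoride cleavage of the silyl ether followed by acid-catalysed lactonisation closes the six-membered lactone onto the unhindered C11 ester and not onto the neopentyl C4 ester, which is trans to C6 on ring A and would give a strained trans-fused five-membered lactone.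

Step 15
Reactants: 21 alkynyl lactone
Product: 22 methyl (1R,4S,8R,8aR)-4,8-dimethyl-3-oxo-1-[(Z)-prop-1-en-1-yl]-3,4,6,7,8,8a-hexahydro-1H-isochromene-8-carboxylate (4R,5R,6R; 9S drawn)
Conditions: H2 (1 atm), Pd/CaCO3 poisoned with Pb(OAc)2, quinoline, EtOAc, rt
Reagents that add atoms: none
Why: Lindlar semihydrogenation adds hydrogen syn to the alkyne and stops at the (Z)-propenyl group, leaving the trisubstituted C1=C10 alkene and the allylic lactone C–O bond intact.

Step 16
Reactants: 22 (Z)-propenyl lactone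
Product: 25 (1S,2R,4aR,5R)-5-(methoxycarbonyl)-1,2,5-trimethyl-1,2,4a,5,6,7-hexahydronaphthalene-1-carboxylic acid (4R,5R,8R,9S), via silyl ketene acetal 23 (not isolated), via trimethylsilyl ester 24 (not isolated)
Conditions: LiN(i-Pr)2, Me3SiCl/Et3N, THF, −78 °C → rt; PhMe, 100 °C; then 1 M HCl
Reagents that add atoms: none
Why: Deprotonation at C9 (alpha to the lactone carbonyl and allylic to C1=C10) and O-silylation give the cyclic ketene acetal 23, whose C9=C11–O–C6–C7=C8 array undergoes a concerted suprafacial [3,3] sigmatropic shift (Ireland–Claisen rearrangement) that forms C8–C9 and breaks C6–O. The closest known reaction type is the ring contraction of silyl ketene acetals of alkenyl-substituted lactones to cycloalkene carboxylic acids. Ring B (C5, C6, C7, C8, C9, C10) closes in a 6-endo sense inside a bicyclo[2.2.2]octane-like array, which enforces a boat transition state because C9 and C6 stay bridged by C10–C5. C9 is controlled by the C6 carbinol configuration, since C8 can reach only the ketene acetal face on which the propenyl group stands, and C8 is controlled by the Z geometry, which turns its methyl group toward the C10–C5 bridge and so trans to C11 and cis to the C9 methyl group. The step needs O- rather than C-silylation and rearrangement faster than loss of the ketene acetal, which the fully substituted enolate carbon, the in-situ chlorosilane quench and the irreversible formation of the silyl ester should secure, while the C4 ester has no alpha hydrogen and the ring fixes the ketene acetal geometry.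

Step 17
Reactants: 25 acid
Product: 27 methyl (1R,5S,6R,8aR)-5-(hydroxymethyl)-1,5,6-trimethyl-1,2,3,5,6,8a-hexahydronaphthalene-1-carboxylate (4R,5R,8R,9S), via acid chloride 26 (not isolated)
Conditions: (COCl)2, DMF (cat.), CH2Cl2, 0 °C → rt; then NaBH4, THF/DMF, 0 °C
Reagents that add atoms: none
Why: Acyl chloride formation and borohydride reduction distinguish C11 from the C4 methyl ester and avoid borane reagents that would hydroborate the two alkenes.

Step 18
Reactants: 27 primary alcohol
Product: 28 methyl (1R,5S,6R,8aR)-5-formyl-1,5,6-trimethyl-1,2,3,5,6,8a-hexahydronaphthalene-1-carboxylate (4R,5R,8R,9S)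
Conditions: Dess–Martin periodinane, CH2Cl2, rt
Reagents that add atoms: none
Why: Dess–Martin oxidation of the neopentyl alcohol gives the non-enolisable C11 aldehyde without over-oxidation.

Step 19
Reactants: 28 aldehyde
Product: 29 methyl (1R,5R,6R,8aR)-5-ethynyl-1,5,6-trimethyl-1,2,3,5,6,8a-hexahydronaphthalene-1-carboxylate (4R,5R,8R,9R by priority change)
Conditions: MeC(O)C(N2)P(O)(OMe)2, K2CO3, MeOH, 0 °C → rt
Reagents that add atoms: dimethyl (1-diazo-2-oxopropyl)phosphonate, CC(=O)C(=[N+]=[N-])P(=O)(OC)OC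
Why: Seyferth–Gilbert homologation with the Ohira–Bestmann reagent converts the non-enolisable aldehyde into the C11≡C12 terminal alkyne in mildly basic methanol, in which the methyl ester can only exchange with itself.

Step 20
Reactants: 30 methyl (R)-2,2-dimethyl-1,3-dioxolane-4-carboxylate
Product: 31 (R)-N-methoxy-N,2,2-trimethyl-1,3-dioxolane-4-carboxamide
Conditions: MeNH(OMe)·HCl, i-PrMgCl, THF, −20 °C
Reagents that add atoms: N,O-dimethylhydroxylamine hydrochloride, CNOC.Cl
Why: Weinreb amide formation by aminolysis of the methyl ester with the magnesium amide at low temperature keeps the alpha-alkoxy stereocentre intact.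

Step 21
Reactants: 31 Weinreb amide
Product: 32 1-[(4R)-2,2-dimethyl-1,3-dioxolan-4-yl]ethan-1-one
Conditions: MeMgBr, THF, 0 °C
Reagents that add atoms: methylmagnesium bromide, C[Mg]Br
Why: In this Weinreb ketone synthesis the amide takes up one equivalent of the Grignard reagent and releases the methyl ketone only on work-up, so the future C14 centre is never exposed to base as a ketone.

Step 22
Reactants: 29 terminal alkyne; 32 methyl ketone
Product: 34 methyl (1R,5S,6R,8aR)-5-{(3S)-3-[(4R)-2,2-dimethyl-1,3-dioxolan-4-yl]-3-hydroxybut-1-yn-1-yl}-1,5,6-trimethyl-1,2,3,5,6,8a-hexahydronaphthalene-1-carboxylate (4R,5R,8R,9S,13S,14R), via lithium acetylide 33 (not isolated)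
Conditions: 29, LiN(i-Pr)2, THF, −78 °C; then 32, −78 °C
Reagents that add atoms: none
Why: 1,2-Addition of the lithium acetylide to the alpha-alkoxy ketone should follow the Felkin–Anh model (C14–O bond antiperiplanar to the incoming nucleophile in weakly chelating tetrahydrofuran), which places the new C13 hydroxyl anti to the C14 oxygen in the C12–C15 zigzag and so gives (13S), and the amide base spares the hindered C4 ester.

Step 23
Reactants: 34 propargylic alcohol
Product: 35 methyl (1R,5S,6R,8aR)-5-{(3S)-3-[(4R)-2,2-dimethyl-1,3-dioxolan-4-yl]-3-hydroxybutyl}-1,5,6-trimethyl-1,2,3,5,6,7,8,8a-octahydronaphthalene-1-carboxylate (4R,5R,8R,9S,13S,14R)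
Conditions: H2 (4 atm), RhCl(PPh3)3 (20 mol %), PhH/EtOH, 40 °C
Reagents that add atoms: none
Why: Chemoselective homogeneous hydrogenation with RhCl(PPh3)3 saturates the alkyne and the cis-disubstituted C6=C7 alkene but not the hindered trisubstituted C1=C10 alkene, and it creates no stereocentre.

Step 24
Reactants: 35 acetonide
Product: 36 methyl (1R,5S,6R,8aR)-1,5,6-trimethyl-5-[(3S,4R)-3,4,5-trihydroxy-3-methylpentyl]-1,2,3,5,6,7,8,8a-octahydronaphthalene-1-carboxylate
Conditions: AcOH/H2O/THF (3:1:1), 40 °C
Reagents that add atoms: none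
Why: Acid-catalysed acetal hydrolysis frees the C14 and C15 hydroxyls under conditions too mild to ionise the tertiary C13 alcohol or move the C1=C10 alkene.

Step 25
Reactants: 36 triol
Product: 37 methyl (1R,5S,6R,8aR)-5-[(3S,4R)-4,5-diacetoxy-3-hydroxy-3-methylpentyl]-1,5,6-trimethyl-1,2,3,5,6,7,8,8a-octahydronaphthalene-1-carboxylate (target, CNP0238486.1)
Conditions: Ac2O, pyridine, rt
Reagents that add atoms: acetic anhydride, CC(=O)OC(C)=O
Why: Selective O-acetylation with acetic anhydride in pyridine without a nucleophilic catalyst esterifies the primary and secondary hydroxyls and leaves the tertiary C13 hydroxyl free.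

Compound list
1 | mesaconic acid | C/C(=C\C(=O)O)/C(=O)O | starting material
2 | dimethyl mesaconate | C/C(=C\C(=O)OC)/C(=O)OC | intermediate
3 | (E)-4-methoxy-3-methyl-4-oxobut-2-enoic acid | C/C(=C\C(=O)O)/C(=O)OC | intermediate
4 | mixed pivalic anhydride of 3 | C/C(=C\C(=O)OC(=O)C(C)(C)C)/C(=O)OC | intermediate (not isolated)
5 | methyl (E)-2-methyl-4-oxo-4-(2-oxo-1,3-oxazolidin-3-yl)but-2-enoate | C/C(=C\C(=O)N1CCOC1=O)/C(=O)OC | intermediate
6 | (E)-crotonaldehyde | C/C=C/C=O | starting material
7 | (E)-1-(triethylsilyloxy)buta-1,3-diene | C=C/C=C/O[Si](CC)(CC)CC | intermediate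
8 | methyl (1R,5R,6S)-1-methyl-6-[(2-oxo-1,3-oxazolidin-3-yl)carbonyl]-5-(triethylsilyloxy)cyclohex-3-ene-1-carboxylate | COC(=O)[C@]1(C)CC=C[C@@H](O[Si](CC)(CC)CC)[C@H]1C(=O)N1CCOC1=O | intermediate
9 | methyl (1R,5R,6S)-6-[methoxy(methyl)carbamoyl]-1-methyl-5-(triethylsilyloxy)cyclohex-3-ene-1-carboxylate | COC(=O)[C@]1(C)CC=C[C@@H](O[Si](CC)(CC)CC)[C@H]1C(=O)N(C)OC | intermediate
10 | methyl (1R,5R,6S)-6-(but-2-ynoyl)-1-methyl-5-(triethylsilyloxy)cyclohex-3-ene-1-carboxylate | COC(=O)[C@]1(C)CC=C[C@@H](O[Si](CC)(CC)CC)[C@H]1C(=O)C#CC | intermediate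
11 | methyl (1R,5R,6R)-6-[(1S)-1-hydroxybut-2-yn-1-yl]-1-methyl-5-(triethylsilyloxy)cyclohex-3-ene-1-carboxylate | COC(=O)[C@]1(C)CC=C[C@@H](O[Si](CC)(CC)CC)[C@H]1[C@H](O)C#CC | intermediate
12 | methyl (1R,5R,6S)-6-[(1S)-1-(tert-butyldimethylsilyloxy)but-2-yn-1-yl]-1-methyl-5-(triethylsilyloxy)cyclohex-3-ene-1-carboxylate | COC(=O)[C@]1(C)CC=C[C@@H](O[Si](CC)(CC)CC)[C@H]1[C@H](O[Si](C)(C)C(C)(C)C)C#CC | intermediate
13 | methyl (1R,5R,6S)-6-[(1S)-1-(tert-butyldimethylsilyloxy)but-2-yn-1-yl]-5-hydroxy-1-methylcyclohex-3-ene-1-carboxylate | COC(=O)[C@]1(C)CC=C[C@@H](O)[C@H]1[C@H](O[Si](C)(C)C(C)(C)C)C#CC | intermediate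
14 | methyl (1R,2R)-2-[(1S)-1-(tert-butyldimethylsilyloxy)but-2-yn-1-yl]-1-methyl-3-oxocyclohex-4-ene-1-carboxylate | COC(=O)[C@]1(C)CC=CC(=O)[C@H]1[C@H](O[Si](C)(C)C(C)(C)C)C#CC | intermediate
15 | lithium C1(10)-enolate formed from 14 by hydride addition at C2 | COC(=O)[C@]1(C)CCC=C(O[Li])[C@H]1[C@H](O[Si](C)(C)C(C)(C)C)C#CC | intermediate (not isolated)
16 | methyl (1R,2R)-2-[(1S)-1-(tert-butyldimethylsilyloxy)but-2-yn-1-yl]-1-methyl-3-(trifluoromethylsulfonyloxy)cyclohex-3-ene-1-carboxylate | COC(=O)[C@]1(C)CCC=C(OS(=O)(=O)C(F)(F)F)[C@H]1[C@H](O[Si](C)(C)C(C)(C)C)C#CC | intermediate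
17 | methyl 2-bromopropanoate (racemic) | CC(Br)C(=O)OC | starting material
18 | bromo(1-methoxy-1-oxopropan-2-yl)zinc | COC(=O)C(C)[Zn]Br | intermediate (not isolated)
19 | methyl (1R,2R)-2-[(1S)-1-(tert-butyldimethylsilyloxy)but-2-yn-1-yl]-3-(1-methoxy-1-oxopropan-2-yl)-1-methylcyclohex-3-ene-1-carboxylate (C9 epimers) | COC(=O)[C@]1(C)CCC=C(C(C)C(=O)OC)[C@H]1[C@H](O[Si](C)(C)C(C)(C)C)C#CC | intermediate
20 | methyl (1R,2R)-2-[(1S)-1-hydroxybut-2-yn-1-yl]-3-(1-methoxy-1-oxopropan-2-yl)-1-methylcyclohex-3-ene-1-carboxylate (C9 epimers) | COC(=O)[C@]1(C)CCC=C(C(C)C(=O)OC)[C@H]1[C@H](O)C#CC | intermediate (not isolated)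
21 | methyl (1S,4S,8R,8aR)-4,8-dimethyl-3-oxo-1-(prop-1-yn-1-yl)-3,4,6,7,8,8a-hexahydro-1H-isochromene-8-carboxylate (C9 epimer also carried) | COC(=O)[C@]1(C)CCC=C2[C@H]1[C@@H](C#CC)OC(=O)[C@H]2C | intermediate
22 | methyl (1R,4S,8R,8aR)-4,8-dimethyl-3-oxo-1-[(Z)-prop-1-en-1-yl]-3,4,6,7,8,8a-hexahydro-1H-isochromene-8-carboxylate (C9 epimer also carried) | COC(=O)[C@]1(C)CCC=C2[C@H]1[C@@H](/C=C\C)OC(=O)[C@H]2C | intermediate
23 | methyl (1R,8R,8aR)-4,8-dimethyl-1-[(Z)-prop-1-en-1-yl]-3-(trimethylsilyloxy)-6,7,8,8a-tetrahydro-1H-isochromene-8-carboxylate (silyl ketene acetal) | COC(=O)[C@]1(C)CCC=C2[C@H]1[C@@H](/C=C\C)OC(O[Si](C)(C)C)=C2C | intermediate (not isolated)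
24 | trimethylsilyl ester of 25 | COC(=O)[C@]1(C)CCC=C2[C@H]1C=C[C@@H](C)[C@]2(C)C(=O)O[Si](C)(C)C | intermediate (not isolated)
25 | (1S,2R,4aR,5R)-5-(methoxycarbonyl)-1,2,5-trimethyl-1,2,4a,5,6,7-hexahydronaphthalene-1-carboxylic acid | COC(=O)[C@]1(C)CCC=C2[C@H]1C=C[C@@H](C)[C@]2(C)C(=O)O | intermediate
26 | acid chloride of 25 | COC(=O)[C@]1(C)CCC=C2[C@H]1C=C[C@@H](C)[C@]2(C)C(Cl)=O | intermediate (not isolated)
27 | methyl (1R,5S,6R,8aR)-5-(hydroxymethyl)-1,5,6-trimethyl-1,2,3,5,6,8a-hexahydronaphthalene-1-carboxylate | COC(=O)[C@]1(C)CCC=C2[C@H]1C=C[C@@H](C)[C@]2(C)CO | intermediate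
28 | methyl (1R,5S,6R,8aR)-5-formyl-1,5,6-trimethyl-1,2,3,5,6,8a-hexahydronaphthalene-1-carboxylate | COC(=O)[C@]1(C)CCC=C2[C@H]1C=C[C@@H](C)[C@]2(C)C=O | intermediate
29 | methyl (1R,5R,6R,8aR)-5-ethynyl-1,5,6-trimethyl-1,2,3,5,6,8a-hexahydronaphthalene-1-carboxylate | COC(=O)[C@]1(C)CCC=C2[C@H]1C=C[C@@H](C)[C@]2(C)C#C | intermediate
30 | methyl (R)-2,2-dimethyl-1,3-dioxolane-4-carboxylate | COC(=O)[C@H]1COC(C)(C)O1 | starting material
31 | (R)-N-methoxy-N,2,2-trimethyl-1,3-dioxolane-4-carboxamide | CON(C)C(=O)[C@H]1COC(C)(C)O1 | intermediate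
32 | 1-[(4R)-2,2-dimethyl-1,3-dioxolan-4-yl]ethan-1-one | CC(=O)[C@H]1COC(C)(C)O1 | intermediate
33 | lithium acetylide of 29 | COC(=O)[C@]1(C)CCC=C2[C@H]1C=C[C@@H](C)[C@]2(C)C#C[Li] | intermediate (not isolated)
34 | methyl (1R,5S,6R,8aR)-5-{(3S)-3-[(4R)-2,2-dimethyl-1,3-dioxolan-4-yl]-3-hydroxybut-1-yn-1-yl}-1,5,6-trimethyl-1,2,3,5,6,8a-hexahydronaphthalene-1-carboxylate | COC(=O)[C@]1(C)CCC=C2[C@H]1C=C[C@@H](C)[C@]2(C)C#C[C@](C)(O)[C@H]1COC(C)(C)O1 | intermediate
35 | methyl (1R,5S,6R,8aR)-5-{(3S)-3-[(4R)-2,2-dimethyl-1,3-dioxolan-4-yl]-3-hydroxybutyl}-1,5,6-trimethyl-1,2,3,5,6,7,8,8a-octahydronaphthalene-1-carboxylate | COC(=O)[C@]1(C)CCC=C2[C@H]1CC[C@@H](C)[C@]2(C)CC[C@](C)(O)[C@H]1COC(C)(C)O1 | intermediate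
36 | methyl (1R,5S,6R,8aR)-1,5,6-trimethyl-5-[(3S,4R)-3,4,5-trihydroxy-3-methylpentyl]-1,2,3,5,6,7,8,8a-octahydronaphthalene-1-carboxylate | COC(=O)[C@]1(C)CCC=C2[C@H]1CC[C@@H](C)[C@]2(C)CC[C@](C)(O)[C@H](O)CO | intermediate
37 | methyl (1R,5S,6R,8aR)-5-[(3S,4R)-4,5-diacetoxy-3-hydroxy-3-methylpentyl]-1,5,6-trimethyl-1,2,3,5,6,7,8,8a-octahydronaphthalene-1-carboxylate | COC(=O)[C@]1(C)CCC=C2[C@H]1CC[C@@H](C)[C@]2(C)CC[C@](C)(O)[C@@H](COC(C)=O)OC(C)=O | target

Total step count: 25 (22 on the main line, 1 for diene 7, 2 for ketone 32).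
Longest linear sequence: 22 steps (steps 1–3, 5–19 and 22–25).

Steps most likely to fail

Step 16. The amide base may add to the lactone carbonyl instead of removing the C9 hydrogen, silylation may occur on carbon, or the ketene acetal may lose its silyl group or fragment before the crowded boat with the inside methyl group is reached. The fallback generates the same ketene acetal without base, as a reductive Ireland–Claisen sequence. It sets out from triflate 16: Lindlar semihydrogenation should give the (Z)-propenyl triflate F1. Stille coupling of F1 with methyl 2-(tributylstannyl)acrylate (Pd(PPh3)4, CuI, DMF) should give the dienyl acrylate F2. HF·pyridine and then PPTS should give the alpha-methylene lactone F3. Conjugate hydride addition to the exocyclic methylene of F3 with LiBH(s-Bu)3, followed by Me3SiCl, should give ketene acetal 23, where the fallback rejoins the route and proceeds by heating to 25.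

Step 5. The copper Lewis acid may divert the silyl dienol ether into a stepwise conjugate addition with silyl transfer, or it may discriminate poorly between the faces of the trisubstituted dienophile. The fallback replaces catalyst control by auxiliary control. It sets out from acid 3, which is coupled by the method of step 3 with (R)-4-benzyl-1,3-oxazolidin-2-one to give the chiral imide F4. Cycloaddition of F4 with diene 7 promoted by Me2AlCl (CH2Cl2, −78 °C), in which the benzyl group of the aluminium chelate covers the Si face of the imide alpha carbon, should give the cycloadduct F5. Under the conditions of step 6, F5 is converted into Weinreb amide 9, where the fallback rejoins the route.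

Step 13. Transmetalation and reductive elimination of the secondary zinc enolate at the hindered C10 may be slower than protonation of the zinc reagent or reduction of the triflate, and the new double bond may slip into conjugation with the ester. The fallback reverses the polarity of the partners. It sets out from triflate 16: Miyaura borylation (B2pin2, PdCl2(PPh3)2, PPh3, KOPh, PhMe, 50 °C) should give the alkenyl pinacol boronate F6. Suzuki–Miyaura coupling of F6 with bromo ester 17 (Pd(OAc)2, P(o-Tol)3, K3PO4, THF/H2O) should give diester 19, where the fallback rejoins the route.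

Further compounds
F1 | step 16 | methyl (1R,2R)-2-[(1R,2Z)-1-(tert-butyldimethylsilyloxy)but-2-en-1-yl]-1-methyl-3-(trifluoromethylsulfonyloxy)cyclohex-3-ene-1-carboxylate | COC(=O)[C@]1(C)CCC=C(OS(=O)(=O)C(F)(F)F)[C@H]1[C@H](O[Si](C)(C)C(C)(C)C)/C=C\C
F2 | step 16 | methyl (1R,2R)-2-[(1R,2Z)-1-(tert-butyldimethylsilyloxy)but-2-en-1-yl]-3-(3-methoxy-3-oxoprop-1-en-2-yl)-1-methylcyclohex-3-ene-1-carboxylate | COC(=O)[C@]1(C)CCC=C(C(=C)C(=O)OC)[C@H]1[C@H](O[Si](C)(C)C(C)(C)C)/C=C\C
F3 | step 16 | methyl (1R,8R,8aR)-8-methyl-4-methylidene-3-oxo-1-[(Z)-prop-1-en-1-yl]-3,4,6,7,8,8a-hexahydro-1H-isochromene-8-carboxylate | COC(=O)[C@]1(C)CCC=C2[C@H]1[C@@H](/C=C\C)OC(=O)C2=C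
F4 | step 5 | methyl (E)-4-[(4R)-4-benzyl-2-oxo-1,3-oxazolidin-3-yl]-2-methyl-4-oxobut-2-enoate | C/C(=C\C(=O)N1[C@H](Cc2ccccc2)COC1=O)/C(=O)OC
F5 | step 5 | methyl (1R,5R,6S)-6-{[(4R)-4-benzyl-2-oxo-1,3-oxazolidin-3-yl]carbonyl}-1-methyl-5-(triethylsilyloxy)cyclohex-3-ene-1-carboxylate | COC(=O)[C@]1(C)CC=C[C@@H](O[Si](CC)(CC)CC)[C@H]1C(=O)N1[C@H](Cc2ccccc2)COC1=O
F6 | step 13 | methyl (1R,2R)-2-[(1S)-1-(tert-butyldimethylsilyloxy)but-2-yn-1-yl]-1-methyl-3-(4,4,5,5-tetramethyl-1,3,2-dioxaborolan-2-yl)cyclohex-3-ene-1-carboxylate | COC(=O)[C@]1(C)CCC=C(B2OC(C)(C)C(C)(C)O2)[C@H]1[C@H](O[Si](C)(C)C(C)(C)C)C#CC
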